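**Retrosynthetic overview**
1. The target has one ring, a 2,3-dihydro-4H-pyran-4-one (O1, C2–C6). Its only stereocentre is C2 (R), which carries a (12Z)-henicos-12-enyl chain, and C6 carries a methyl group.
2. Enabling feature: O1–C6(CH3)=C5–C4=O is a cyclic vinylogous ester. C3–C6 plus the methyl group therefore hold the 1,3-dioxygen pattern of acetylacetone, and C2–O1 is a latent aldehyde C=O. C2 plus its chain is the intact C22 skeleton of erucyl alcohol, Z-alkene included.
3. Key disconnection: C2–C3 and O1–C6 are cut together. The forward reaction is a catalytic enantioselective formal hetero-[4+2] of (Z)-docos-13-enal with (E)-4-methoxy-2-(trimethylsilyloxy)penta-1,3-diene. It joins the two halves, closes the only ring, sets C2 from achiral partners, and sheds both activating groups (OSiMe3, OMe) in the same flask.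
4. The diene comes from acetylacetone through the methyl enol ether and the kinetic silyl dienol ether. The aldehyde comes from oxidation of erucyl alcohol.
5. Ring order: the pyranone ring is the only ring and is formed in the last step.

Key step: step 4

Remark on the chemistry: the sense of induction is assumed to follow the uniform behaviour of binaphthol–titanium Lewis acids toward aldehydes, in which the (S)-ligand leaves the Si face open; commercial erucyl alcohol is taken as the pure Z isomer.

Step 1
Reactants: 1 pentane-2,4-dione (acetylacetone)
Product: 2 (E)-4-methoxypent-3-en-2-one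
Conditions: HC(OMe)3 (1.1 equiv), p-TsOH·H2O (cat.), MeOH, 55 °C; distillation
Reagents that add atoms: trimethyl orthoformate, COC(OC)OC
Why: Acid-catalysed orthoester ketalisation of one carbonyl group of the β-diketone followed by loss of methanol (enol ether formation) should stop at the conjugated vinylogous ester, and its E geometry, the thermodynamic one, has no bearing on the later steps.

Step 2
Reactants: 2 (E)-4-methoxypent-3-en-2-one
Product: 4 (E)-4-methoxy-2-(trimethylsilyloxy)penta-1,3-diene, via lithium dienolate 3 (not isolated)
Conditions: LiN(iPr)2 (commercial solution, 1.1 equiv), THF, −78 °C; Me3SiCl (1.2 equiv), −78 °C to rt; pentane, filtration, distillation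
Reagents that add atoms: chlorotrimethylsilane, C[Si](C)(C)Cl; LiN(iPr)2, [Li+].CC(C)[N-]C(C)C (its lithium is held only by 3)
Why: Kinetic α′-deprotonation of a β-alkoxy enone (the regiochemistry of the Stork–Danheiser enolate) at the acetyl methyl group and O-silylation of the cross-conjugated dienolate 3 should give the Danishefsky-type silyloxydiene, which is kept away from water and acid by a non-aqueous work-up.

Step 3
Reactants: 5 (Z)-docos-13-en-1-ol (erucyl alcohol)
Product: 6 (Z)-docos-13-enal
Conditions: PhI(OAc)2 (1.1 equiv), TEMPO (2,2,6,6-tetramethylpiperidin-1-oxyl, 10 mol %), CH2Cl2, rt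
Reagents that add atoms: none
Why: The oxoammonium (TEMPO/PhI(OAc)2) oxidation of a primary alcohol stops at the aldehyde in dry CH2Cl2, since no hydrate can form, and it neither attacks nor isomerises the isolated Z-alkene.

Step 4
Reactants: 6 (Z)-docos-13-enal; 4 (E)-4-methoxy-2-(trimethylsilyloxy)penta-1,3-diene (1.5 equiv)
Product: 9 (2R)-2-[(12Z)-henicos-12-en-1-yl]-6-methyl-2,3-dihydro-4H-pyran-4-one, via O-silyl aldol adduct 7 (not isolated), via hydroxy methoxy enone 8 (not isolated)
Conditions: (S)-1,1'-bi-2-naphthol (20 mol %), Ti(OiPr)4 (10 mol %), 4 Å molecular sieves, toluene, 0 °C; then CF3CO2H (cat.), CH2Cl2, 0 °C; aq. NaHCO3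
Reagents that add atoms: none
Why: The (S)-binaphtholate complex of tetravalent titanium binds the aldehyde oxygen of 6, the unsubstituted CH2 terminus of 4 adds in a Mukaiyama aldol step that makes C2–C3 and passes the silyl group to the aldolate oxygen (7), and catalytic CF3CO2H then frees 8, whose hydroxyl adds to the methoxy-bearing β-carbon of the enone and expels methanol to make O1–C6. The closest known reaction type is the binaphthol/Ti(OiPr)4-catalysed enantioselective formal hetero-Diels–Alder reaction of Danishefsky-type 1-methoxy-3-silyloxydienes, methyl-substituted ones at the methoxy terminus included, with unbranched aliphatic aldehydes. The single ring closes by a 6-endo-trig oxa-Michael addition–elimination, so that the overall event is a stepwise [4+2] of the aldehyde C=O across the two termini of the diene. The only stereocentre, C2, is controlled by the catalyst alone: the (S)-ligand should shield the Re face of the bound aldehyde, attack on the Si face gives R, and the cyclisation leaves the C2–O bond untouched. The step needs regioselectivity (secured by the joint electron push of OSiMe3 and OMe onto the terminal CH2) and chemoselectivity (the isolated Z-alkene is inert to the oxophilic Lewis acid and to cold dilute acid, and the non-basic medium spares the enolisable aldehyde from self-aldol reaction), but it needs no control of diene geometry, since E and Z forms of 4 converge once C6 becomes trigonal. The bicarbonate quench keeps stronger base away from 9, whose C2–O1 bond could otherwise open by β-elimination and reclose without stereocontrol.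

**Compound list**
1 | pentane-2,4-dione (acetylacetone) | CC(=O)CC(C)=O | starting material
2 | (E)-4-methoxypent-3-en-2-one | CC(=O)/C=C(\C)OC | intermediate
3 | lithium (3E)-4-methoxypenta-1,3-dien-2-olate | [Li+].C=C([O-])/C=C(\C)OC | intermediate
4 | (E)-4-methoxy-2-(trimethylsilyloxy)penta-1,3-diene | C=C(O[Si](C)(C)C)/C=C(\C)OC | intermediate
5 | (Z)-docos-13-en-1-ol (erucyl alcohol) | CCCCCCCC/C=C\CCCCCCCCCCCCO | starting material
6 | (Z)-docos-13-enal | CCCCCCCC/C=C\CCCCCCCCCCCC=O | intermediate
7 | (2E,6R,18Z)-2-methoxy-6-(trimethylsilyloxy)heptacosa-2,18-dien-4-one | CCCCCCCC/C=C\CCCCCCCCCCC[C@@H](O[Si](C)(C)C)CC(=O)/C=C(\C)OC | intermediate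
8 | (2E,6R,18Z)-6-hydroxy-2-methoxyheptacosa-2,18-dien-4-one | CCCCCCCC/C=C\CCCCCCCCCCC[C@@H](O)CC(=O)/C=C(\C)OC | intermediate
9 | (2R)-2-[(12Z)-henicos-12-en-1-yl]-6-methyl-2,3-dihydro-4H-pyran-4-one | CCCCCCCC/C=C\CCCCCCCCCCC[C@@H]1CC(=O)C=C(C)O1 | target

Total step count: 4. Longest linear sequence: 3 (steps 1, 2 and 4).

**Steps most likely to fail**

1. Step 4.
   - What may go wrong: facial discrimination at the unbranched aldehyde may be eroded by an achiral, silyl-cation-catalysed background aldol reaction. Turnover with the fully substituted methoxy terminus may be slow. The acid stage may allow partial ring opening and reclosure at C2–O1.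
   - Fallback: it sets out from 6 and comes back at 9, and it replaces catalyst control by reagent control and a linear build-up of the diketone. Brown allylation of 6 with (−)-B-allyldiisopinocampheylborane (the reagent derived from (+)-α-pinene; Et2O, −78 °C; then NaOH, H2O2) should attack the Si face and give (4R,16Z)-pentacosa-1,16-dien-4-ol F1. Silylation (tBuMe2SiCl, imidazole, DMF) should give tert-butyl(dimethyl){[(4R,16Z)-pentacosa-1,16-dien-4-yl]oxy}silane F2. Tsuji–Wacker oxidation (PdCl2, CuCl, O2, DMF/H2O), which takes the terminal alkene in preference to the internal Z-alkene, should give (4R,16Z)-4-[(tert-butyldimethylsilyl)oxy]pentacos-16-en-2-one F3. Kinetic enolisation at the methyl group (LiN(iPr)2, THF, −78 °C) and C-acylation with 1-acetylbenzotriazole should give (6R,18Z)-6-[(tert-butyldimethylsilyl)oxy]heptacos-18-ene-2,4-dione F4. Aqueous HF in MeCN should free (6R,18Z)-6-hydroxyheptacos-18-ene-2,4-dione F5, which cyclodehydrates under the same acidic conditions to 9.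

2. Step 2.
   - What may go wrong: γ-deprotonation at the vinylogous methyl group may compete. Proton exchange may equilibrate the dienolate regiochemistry, and the diene may hydrolyse during isolation.

3. Step 3.
   - What may go wrong: the aldehyde may be over-oxidised through its hydrate if moisture enters. The long-chain aldehyde may self-condense or oxidise in air on storage, and the alkene geometry may drift.
   - Fallback: it sets out from 5 and comes back at 6, and it reaches the aldehyde by reduction from the acid level instead of by partial oxidation. Exhaustive oxidation (PhI(OAc)2, 2.2 equiv, TEMPO cat., MeCN/H2O) should give (Z)-docos-13-enoic acid (erucic acid) F6, which can also be bought. 1,1'-Carbonyldiimidazole followed by MeNH(OMe)·HCl should give the Weinreb amide (Z)-N-methoxy-N-methyldocos-13-enamide F7. iBu2AlH (THF, −78 °C) should stop at a chelated tetrahedral adduct that releases 6 only on work-up, so that fresh aldehyde can be made just before step 4.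

**Further compounds**
F1 | step 4 | (4R,16Z)-pentacosa-1,16-dien-4-ol | CCCCCCCC/C=C\CCCCCCCCCCC[C@@H](O)CC=C
F2 | step 4 | tert-butyl(dimethyl){[(4R,16Z)-pentacosa-1,16-dien-4-yl]oxy}silane | CCCCCCCC/C=C\CCCCCCCCCCC[C@@H](O[Si](C)(C)C(C)(C)C)CC=C
F3 | step 4 | (4R,16Z)-4-[(tert-butyldimethylsilyl)oxy]pentacos-16-en-2-one | CCCCCCCC/C=C\CCCCCCCCCCC[C@@H](O[Si](C)(C)C(C)(C)C)CC(C)=O
F4 | step 4 | (6R,18Z)-6-[(tert-butyldimethylsilyl)oxy]heptacos-18-ene-2,4-dione | CCCCCCCC/C=C\CCCCCCCCCCC[C@@H](O[Si](C)(C)C(C)(C)C)CC(=O)CC(C)=O
F5 | step 4 | (6R,18Z)-6-hydroxyheptacos-18-ene-2,4-dione | CCCCCCCC/C=C\CCCCCCCCCCC[C@@H](O)CC(=O)CC(C)=O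
F6 | step 3 | (Z)-docos-13-enoic acid (erucic acid) | CCCCCCCC/C=C\CCCCCCCCCCCC(=O)O
F7 | step 3 | (Z)-N-methoxy-N-methyldocos-13-enamide | CCCCCCCC/C=C\CCCCCCCCCCCC(=O)N(C)OC
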